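Take G as the limiting reagent: charged equal to J, it covers half of J and E together, and each product molecule costs one G.

the same everywhere: J 0.069 M; E 0.069 M
- birch: G 1 equiv; L 0.095 mol%; run made earlier
- oak: G 1 equiv; L 0.14 mol%; run made earlier
- flask: G 1.00 equiv; L 0.19 mol%; time 50 h

- birch (time / h: J / %, E / %): 5.00: 48.2, 48.7; 10.0: 41.9, 46.5; 15.0: 38.5, 45.2; 30.0: 34.5, 42.1; 60.0: 33.7, 41.7
- oak (time / h: J / %, E / %): 12.0: 35.9, 44.2; 25.0: 31.6, 40.3; 40.0: 31.9, 41.1; 50.0: 31.2, 42.0; 60.0: 31.2, 42.8

(readings scatter by 1 percentage point)

- part of the J and E charged together that has reacted at 50 h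
- excess of X over Q in the product at 50 h
- excess of E over J among what is left of the two at 50 h

- D is single-handed; J and E are mirror images of each other, charged as a racemate, each of them at the stated concentration
- on the list of suspects stand: L -> D; X <-> Q; G + D + E -> D + Q; G -> Z; G + D + J -> D + X
- an excess is below zero if the other one leads

Climb the ladder of times, fastest rung first. Activation of L to D: birch loses 3.10% of J and E by 5.00 h, then loses faster, 8.5 percentage points by 10.0 h, so D grows over hours. The stop: oak shows no further loss beyond scatter after 25.0 h, earlier than 50 h. The suspects remove no D, so assume the stop marks the end of G.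

Now write the balance of G: with c the converted part and g its charge on the same scale, G goes to product or Z. Define the partition ratio ρ as product formed per Z formed, c/(g − c). Oak's last 3 readings give c = 26.6%, so ρ = 1.14. Product needs D and Z does not, so scale ρ with the loading of L: my flask reckoning gives ρ = 1.54 and c = 30.3%. Hold this as rough: birch's last two readings give c = 24.0% and ρ = 0.923, more than the scaled 0.771.

The forecast gives 30.5%, 36% and 16%, reached “when the reaction is essentially finished”.

The flask gives c = 28.7%, an excess of X over Q of 0.0107% and an excess of E over J of 14.9%.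

    L → D (k = 0.00160 /min)
    X ⇌ Q (k = 0.00240 /min)
    G + D + E → D + Q (k = 120 /M²/min)
    G → Z (k = 9.00 × 10⁻⁴ /min)
    G + D + J → D + X (k = 300 /M²/min)

By X ⇌ Q alone, both ways together, X and Q relax with a half-life of 2.41 h, short against 50 h. The flask's ρ is 1.35, less than the reckoned 1.54.

For a neighbour of the flask, charged with 0.11 mol% of L, oak's ρ scales to 0.893, which gives c = 23.6%. The computed value is 24.0%.

(The data are simulated with made-up constants.)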